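**Plan**

Labels used: N4; azepine methylenes C5–C8; enamine C9=C9a; carbinol C1; pyrroline C2, C3; C10 (ethyl); fused lactone O–C11, C12, C13 (methyl), C14; side-chain lactone C18–C21.
Cuts, last-formed bond first: N4–C5 and N4–C9a (primary amine, C9a ketone, C5 chloride); C18–C19 (acrylate allylation of a C18 aldehyde); C12–C13 together with C1–O (radical closure with O2 capture); C1–C2 (Negishi); C10–ethyl and C9–C8 (enolate ethylation; conjugate addition to a ketal-protected cyclohexenone).
What makes the key step possible: in the carbocycle, the branch-bearing C12 and the carbinol C1 are neighbours, with C1 next to C9a and C12 next to the oxygenated C11. With C9a as a ketone and C1=C12 as its conjugated alkene, a 2-bromoallyl acetal on the C11 oxygen gives a C13 radical that reaches C12 through a five-membered transition state and passes the unpaired electron to C1, where dioxygen takes it.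
Ring order forward: carbocycle (from 1), fused lactol/lactone ring (step 10), side-chain lactone (step 14), pyrroline then azepine (step 16).
Stereochemistry: C9 from the asymmetric conjugate addition (a relay centre, erased in the enamine), then C10 by trans ethylation, then C11 by L-Selectride (cis to ethyl). C12 and C1 come from the cis-fused radical closure and convex-face O2 capture, C13 and C20 from hydrogenation of the two α-methylene lactones, C3 from D-serine, and C18 from chelation-controlled allylation.

Key step: step 10

Assumption: the copper/phosphoramidite catalyst is taken to add to ketal 1 with the facial sense known for cyclohex-2-enone, so the (S,R,R)-ligand is written; were the sense opposite, the mirror-image ligand would be used and nothing else changes.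

**Route**

Step 1
Reactants: 1 1,4-dioxaspiro[4.5]dec-6-en-8-one; 2 1-chloro-4-iodobutane
Product: 5 (6R)-6-(4-chlorobutyl)-8-(trimethylsilyloxy)-1,4-dioxaspiro[4.5]dec-7-ene, via bis(4-chlorobutyl)zinc 3 (not isolated), via zinc enolate 4 (not isolated)
Conditions: 2, Et2Zn (neat), CuI (cat.), 50 °C, then volatiles off in vacuo; Cu(OTf)2 (2 mol%), (S,R,R)-binaphthol bis(1-phenylethyl)amine phosphoramidite (4 mol%), 1, toluene, −30 °C; TMSOTf, −30 → 0 °C; Et3N quench
Reagents that add atoms: trimethylsilyl trifluoromethanesulfonate, C[Si](C)(C)OS(=O)(=O)C(F)(F)F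
Why: Iodine–zinc exchange turns 2 into the functionalised dialkylzinc, whose copper/phosphoramidite-catalysed asymmetric conjugate addition (a reaction class established for functionalised dialkylzincs and for ketal-protected enediones) should deliver the chlorobutyl group to C9 under ligand control, and O-silylation of the zinc enolate fixes the C10=C11 enolate for the next step.

Step 2
Reactants: 5; 6 iodoethane
Product: 7 (6R,7R)-6-(4-chlorobutyl)-7-ethyl-1,4-dioxaspiro[4.5]decan-8-one
Conditions: MeLi, THF, 0 °C; then EtI, HMPA, −78 → −20 °C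
Reagents that add atoms: none
Why: Methyllithium cleaves the silyl enol ether to the regiodefined lithium enolate, and enolate alkylation by iodoethane is expected anti to the adjacent C9 substituent, which sets C10 trans to C9.

Step 3
Reactants: 7
Product: 8 (6R,7R,8S)-6-(4-chlorobutyl)-7-ethyl-1,4-dioxaspiro[4.5]decan-8-ol
Conditions: L-Selectride, THF, −78 °C; then H2O
Reagents that add atoms: none
Why: A bulky trialkylborohydride reduces 2-alkylcyclohexanones by equatorial attack, so the new C11 hydroxyl should be axial and cis to the equatorial C10 ethyl group (diastereoselective ketone reduction), and the ketal removes any competing carbonyl.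

Step 4
Reactants: 8
Product: 9 (2R,3R,4S)-2-(4-chlorobutyl)-3-ethyl-4-hydroxycyclohexan-1-one
Conditions: 1 M HCl, THF, rt
Reagents that add atoms: water, O
Why: Acid-catalysed ketal hydrolysis frees the C9a ketone; C9, now α to the carbonyl, already holds the more stable trans arrangement, and the γ-hydroxyl cannot leave by an E1cB path.

Step 5
Reactants: 9
Product: 12 (4S,5R,6R)-6-(4-chlorobutyl)-5-ethyl-4-hydroxycyclohex-2-en-1-one, via bis-silyl enol ether 10 (not isolated), via silyl ether enone 11 (not isolated)
Conditions: LDA (2.3 equiv), TMSCl, THF, −78 °C; Pd(OAc)2 (1.05 equiv), MeCN, rt; dilute aq. HCl work-up, 0 °C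
Reagents that add atoms: none
Why: Saegusa–Ito dehydrogenation: after O-deprotonation LDA removes the less hindered C1 proton rather than the branched C9 one, TMSCl traps alkoxide and enolate, Pd(OAc)2 converts the silyl enol ether into the C1=C12 enone, and mild acid returns the C11 hydroxyl.

Step 6
Reactants: 12
Product: 13 (4R,5R,6R)-6-(4-chlorobutyl)-5-ethyl-4-hydroxy-2-iodocyclohex-2-en-1-one
Conditions: I2, pyridine, CH2Cl2, 0 °C → rt
Reagents that add atoms: iodine, II
Why: α-Iodination of the enone by iodine/pyridine (conjugate addition of pyridine, C-iodination, elimination) places iodine on C1 and leaves the free hydroxyl and the alkyl chloride untouched.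

Step 7
Reactants: 14 tert-butyl N-[(2S)-1-(benzyloxy)-3-hydroxypropan-2-yl]carbamate (N-Boc-O-benzyl-D-serinol)
Product: 15 tert-butyl N-[(2R)-1-(benzyloxy)-3-iodopropan-2-yl]carbamate
Conditions: I2, PPh3, imidazole, CH2Cl2, 0 °C → rt
Reagents that add atoms: iodine, II
Why: Appel-type iodination of the primary alcohol is the usual entry to serine-derived iodides for organozinc chemistry and does not touch the stereocentre.

Step 8
Reactants: 13; 15
Product: 17 tert-butyl N-[(2S)-1-(benzyloxy)-3-[(3R,4R,5R)-5-(4-chlorobutyl)-4-ethyl-3-hydroxy-6-oxocyclohex-1-en-1-yl]propan-2-yl]carbamate, via alkylzinc iodide 16 (not isolated)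
Conditions: 15, Zn dust (TMSCl-activated), DMF, rt; solution transferred to 13, Pd2(dba)3 (2.5 mol%), P(o-tol)3 (10 mol%), DMF, rt
Reagents that add atoms: none
Why: Zinc insertion in DMF gives the β-amido alkylzinc iodide, which is coupled at once with the reactive α-iodoenone in a Negishi reaction so that C1–C2 bond formation outruns β-elimination of the carbamate; an excess of the zinc reagent allows for the free hydroxyl.

Step 9
Reactants: 17; 18 methoxyallene (1-methoxypropa-1,2-diene)
Product: 19 tert-butyl N-[(2S)-1-(benzyloxy)-3-{(3R,4R,5R)-3-[(2-bromo-1-methoxyprop-2-en-1-yl)oxy]-5-(4-chlorobutyl)-4-ethyl-6-oxocyclohex-1-en-1-yl}propan-2-yl]carbamate (both acetal epimers)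
Conditions: NBS, CH2Cl2, −40 → 0 °C
Reagents that add atoms: N-bromosuccinimide, O=C1CCC(=O)N1Br
Why: NBS brominates the central carbon of the alkoxyallene and the resulting 2-bromoallyl oxocarbenium ion is intercepted by the C11 hydroxyl (three-component bromoalkoxylation of alkoxyallenes), giving the 2-bromoallyl mixed acetal without touching C11.

Step 10
Reactants: 19
Product: 21 cis-fused 13-methylidene lactol methyl ether carrying the C1 hydroxyl and the C9a ketone (full name in the list), via C1 hydroperoxide 20 (not isolated)
Conditions: Bu3SnH (slow addition), AIBN (cat.), toluene (high dilution), 60 °C, slow stream of dry air; then PPh3, rt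
Reagents that add atoms: dioxygen, O=O
Why: Bu3Sn• abstracts bromine from the vinyl bromide, the σ-vinyl radical at C13 adds to C12 (the β-carbon of the C9a enone), and the tertiary α-keto radical left at C1 combines with O2 to a peroxyl radical that takes hydrogen from Bu3SnH and so carries the chain; PPh3 then reduces the hydroperoxide. The closest known reactions are the Ueno–Stork haloacetal cyclisation in its vinyl-radical form and the stannane/air oxygenative cyclisation of haloacetals. The one ring closed is the five-membered lactol ring, by 5-exo-trig attack; 6-endo attack at the fully substituted, electron-poor C1 is disfavoured. C12 is set by the tether, since the radical can reach C12 only on the face of the pseudoaxial C11 oxygen and the ring fusion must be cis; C1 is set by approach of O2 to the planar radical on the convex face, anti to the new C12–C13 bond, which places the hydroxyl trans to C13. The step needs ring closure to precede oxygen capture and hydrogen transfer at C13, and oxygen capture to precede hydrogen transfer at C1; the fast addition of a vinyl radical to an enone, high dilution, slow stannane addition and air in place of pure O2 serve both needs. Because the radical carbon is sp2, C13 emerges as an exocyclic methylene and its configuration is settled in step 12.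

Step 11
Reactants: 21
Product: 22 cis-fused α-methylene-γ-lactone (C14 carbonyl) with C1 hydroxyl, C9a ketone, NHBoc and benzyl ether
Conditions: Jones reagent (CrO3, H2SO4, H2O), acetone, 0 °C
Reagents that add atoms: water, O
Why: Jones reagent hydrolyses the lactol methyl ether and oxidises the lactol to the γ-lactone in one operation (Jones oxidation), conditions that a Boc carbamate, a benzyl ether and a tertiary alcohol normally survive at 0 °C.

Step 12
Reactants: 22
Product: 23 (13S)-methyl lactone with free C18 primary alcohol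
Conditions: H2 (1 atm), 10% Pd/C, EtOH, rt
Reagents that add atoms: none
Why: Catalytic hydrogenation should deliver hydrogen to the exocyclic alkene from the convex face of the cis-fused lactone, which puts the C13 methyl on the concave face as required, while the same catalyst removes the benzyl ether by hydrogenolysis and leaves the primary alkyl chloride.

Step 13
Reactants: 23
Product: 24 N-Boc α-amino aldehyde (C18 aldehyde)
Conditions: (COCl)2, DMSO, CH2Cl2, −78 °C; i-Pr2NEt, −78 → −20 °C; used crude
Reagents that add atoms: none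
Why: Swern oxidation gives the N-Boc α-amino aldehyde at low temperature without epimerising C3, and because the oxidant is consumed before the aldehyde is released it does not oxidise a lactol formed with the C1 hydroxyl.

Step 14
Reactants: 24; 25 ethyl 2-(bromomethyl)prop-2-enoate
Product: 27 side-chain α-methylene-γ-butyrolactone with (18S) configuration, via hydroxy ester 26 (not isolated)
Conditions: In powder, THF/H2O, rt; then PPTS (cat.), CH2Cl2, rt
Reagents that add atoms: none
Why: Indium-mediated Barbier allylation with the 2-(bromomethyl)acrylate is expected to pass through a chelate that ties the carbamate to the aldehyde oxygen (Cram-chelate control), so the allyl group adds anti to C2 and gives the syn amino alcohol with (S)-C18, which closes to the α-methylene-γ-butyrolactone on acid catalysis.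

Step 15
Reactants: 27
Product: 28 bis-lactone with (18S,20S) side-chain lactone, NHBoc, C9a ketone and chlorobutyl chain
Conditions: H2 (1 atm), 10% Pd/C, EtOAc, rt
Reagents that add atoms: none
Why: Hydrogenation of an α-methylene-γ-butyrolactone takes place on the face away from the C18 substituent, which gives the cis-2,4-disubstituted lactone with (S)-C20.

Step 16
Reactants: 28
Product: 31 target compound CNP0179500.1, via ammonium trifluoroacetate 29 (not isolated), via cyclic imine 30 (not isolated)
Conditions: TFA, CH2Cl2, 0 °C → rt, concentrate; K2CO3, 4 Å MS, NaI (cat.), MeCN, rt → 60 °C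
Reagents that add atoms: none
Why: Acidolysis of the Boc group frees the amine, which condenses with the C9a ketone to the five-membered cyclic imine (5-exo-trig addition, then dehydration), and the imine nitrogen displaces the iodide-activated primary chloride in a 7-exo-tet N-alkylation whose iminium salt loses the C9 proton to give the tetrasubstituted enamine, the known course of ω-halo ketones with primary amines.

**Compound list**

1 | 1,4-dioxaspiro[4.5]dec-6-en-8-one | O=C1C=CC2(CC1)OCCO2 | starting material
2 | 1-chloro-4-iodobutane | ClCCCCI | starting material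
3 | bis(4-chlorobutyl)zinc | ClCCCC[Zn]CCCCCl | intermediate
4 | (4-chlorobutyl)zinc enolate (C7=C8 enolate) of (6R)-6-(4-chlorobutyl)-1,4-dioxaspiro[4.5]decan-8-one | ClCCCC[Zn]OC1=C[C@@H](CCCCCl)C2(CC1)OCCO2 | intermediate
5 | (6R)-6-(4-chlorobutyl)-8-(trimethylsilyloxy)-1,4-dioxaspiro[4.5]dec-7-ene | C[Si](C)(C)OC1=C[C@@H](CCCCCl)C2(CC1)OCCO2 | intermediate
6 | iodoethane | CCI | starting material
7 | (6R,7R)-6-(4-chlorobutyl)-7-ethyl-1,4-dioxaspiro[4.5]decan-8-one (substituents trans) | CC[C@@H]1[C@@H](CCCCCl)C2(CCC1=O)OCCO2 | intermediate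
8 | (6R,7R,8S)-6-(4-chlorobutyl)-7-ethyl-1,4-dioxaspiro[4.5]decan-8-ol (hydroxyl cis to ethyl) | CC[C@@H]1[C@@H](CCCCCl)C2(CC[C@@H]1O)OCCO2 | intermediate
9 | (2R,3R,4S)-2-(4-chlorobutyl)-3-ethyl-4-hydroxycyclohexan-1-one | CC[C@@H]1[C@@H](CCCCCl)C(=O)CC[C@@H]1O | intermediate
10 | bis(trimethylsilyl) derivative of 9 (C11 silyl ether, C9a=C1 silyl enol ether) | CC[C@@H]1[C@@H](CCCCCl)C(O[Si](C)(C)C)=CC[C@@H]1O[Si](C)(C)C | intermediate
11 | (4S,5R,6R)-6-(4-chlorobutyl)-5-ethyl-4-(trimethylsilyloxy)cyclohex-2-en-1-one | CC[C@@H]1[C@@H](CCCCCl)C(=O)C=C[C@@H]1O[Si](C)(C)C | intermediate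
12 | (4S,5R,6R)-6-(4-chlorobutyl)-5-ethyl-4-hydroxycyclohex-2-en-1-one | CC[C@@H]1[C@@H](CCCCCl)C(=O)C=C[C@@H]1O | intermediate
13 | (4R,5R,6R)-6-(4-chlorobutyl)-5-ethyl-4-hydroxy-2-iodocyclohex-2-en-1-one | CC[C@@H]1[C@@H](CCCCCl)C(=O)C(I)=C[C@@H]1O | intermediate
14 | tert-butyl N-[(2S)-1-(benzyloxy)-3-hydroxypropan-2-yl]carbamate (N-Boc-O-benzyl-D-serinol) | OC[C@H](NC(=O)OC(C)(C)C)COCc1ccccc1 | starting material
15 | tert-butyl N-[(2R)-1-(benzyloxy)-3-iodopropan-2-yl]carbamate | IC[C@H](NC(=O)OC(C)(C)C)COCc1ccccc1 | intermediate
16 | [(2R)-3-(benzyloxy)-2-(tert-butoxycarbonylamino)propyl]zinc iodide | I[Zn]C[C@H](NC(=O)OC(C)(C)C)COCc1ccccc1 | intermediate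
17 | tert-butyl N-[(2S)-1-(benzyloxy)-3-[(3R,4R,5R)-5-(4-chlorobutyl)-4-ethyl-3-hydroxy-6-oxocyclohex-1-en-1-yl]propan-2-yl]carbamate | CC[C@@H]1[C@@H](CCCCCl)C(=O)C(C[C@H](NC(=O)OC(C)(C)C)COCc2ccccc2)=C[C@@H]1O | intermediate
18 | methoxyallene (1-methoxypropa-1,2-diene) | COC=C=C | starting material
19 | 2-bromoallyl mixed acetal of 17 at the C11 oxygen, O–CH(OMe)–C(Br)=CH2 (acetal epimers); the radical precursor | CC[C@@H]1[C@@H](CCCCCl)C(=O)C(C[C@H](NC(=O)OC(C)(C)C)COCc2ccccc2)=C[C@@H]1OC(OC)C(Br)=C | intermediate
20 | C1 hydroperoxide of 21 | CC[C@@H]1[C@@H](CCCCCl)C(=O)[C@](OO)(C[C@H](NC(=O)OC(C)(C)C)COCc3ccccc3)[C@H]2[C@@H]1OC(OC)C2=C | intermediate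
21 | tert-butyl N-[(2S)-1-(benzyloxy)-3-[(3aR,4S,6R,7R,7aR)-6-(4-chlorobutyl)-7-ethyl-4-hydroxy-2-methoxy-3-methylidene-5-oxo-octahydro-1-benzofuran-4-yl]propan-2-yl]carbamate (cis ring fusion, C1 hydroxyl trans to C13, acetal epimers) | CC[C@@H]1[C@@H](CCCCCl)C(=O)[C@](O)(C[C@H](NC(=O)OC(C)(C)C)COCc3ccccc3)[C@H]2[C@@H]1OC(OC)C2=C | intermediate
22 | lactone from 21: 3-methylidene-2,5-dioxo-octahydro-1-benzofuran core, otherwise as 21 | CC[C@@H]1[C@@H](CCCCCl)C(=O)[C@](O)(C[C@H](NC(=O)OC(C)(C)C)COCc3ccccc3)[C@H]2[C@@H]1OC(=O)C2=C | intermediate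
23 | (13S)-methyl lactone with side chain CH2–CH(NHBoc)–CH2OH (3S); C13 methyl cis to the C12–C1 bond | CC[C@@H]1[C@@H](CCCCCl)C(=O)[C@](O)(C[C@H](NC(=O)OC(C)(C)C)CO)[C@H]2[C@@H]1OC(=O)[C@H]2C | intermediate
24 | aldehyde from 23: side chain CH2–CH(NHBoc)–CHO (3S) | CC[C@@H]1[C@@H](CCCCCl)C(=O)[C@](O)(C[C@H](NC(=O)OC(C)(C)C)C=O)[C@H]2[C@@H]1OC(=O)[C@H]2C | intermediate
25 | ethyl 2-(bromomethyl)prop-2-enoate | C=C(CBr)C(=O)OCC | starting material
26 | hydroxy ester: side chain CH2–CH(NHBoc)–CH(OH)–CH2–C(=CH2)–CO2Et with (3S,18S) | CC[C@@H]1[C@@H](CCCCCl)C(=O)[C@](O)(C[C@H](NC(=O)OC(C)(C)C)[C@@H](O)CC(=C)C(=O)OCC)[C@H]2[C@@H]1OC(=O)[C@H]2C | intermediate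
27 | bis-lactone with (2S)-4-methylidene-5-oxooxolan-2-yl group on C3 | CC[C@@H]1[C@@H](CCCCCl)C(=O)[C@](O)(C[C@H](NC(=O)OC(C)(C)C)[C@@H]3CC(=C)C(=O)O3)[C@H]2[C@@H]1OC(=O)[C@H]2C | intermediate
28 | bis-lactone with (2S,4S)-4-methyl-5-oxooxolan-2-yl group on C3 (cis lactone), NHBoc, C9a ketone, 4-chlorobutyl on C9 | CC[C@@H]1[C@@H](CCCCCl)C(=O)[C@](O)(C[C@H](NC(=O)OC(C)(C)C)[C@@H]3C[C@H](C)C(=O)O3)[C@H]2[C@@H]1OC(=O)[C@H]2C | intermediate
29 | trifluoroacetate salt of the primary amine from 28 | CC[C@@H]1[C@@H](CCCCCl)C(=O)[C@](O)(C[C@H](N)[C@@H]3C[C@H](C)C(=O)O3)[C@H]2[C@@H]1OC(=O)[C@H]2C.OC(=O)C(F)(F)F | intermediate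
30 | cyclic imine (1-pyrroline, N4=C9a) with the 4-chlorobutyl chain on C9 | CC[C@@H]1[C@@H](CCCCCl)C3=N[C@H]([C@@H]2C[C@H](C)C(=O)O2)C[C@]3(O)[C@H]2[C@@H]1OC(=O)[C@H]2C | intermediate
31 | CNP0179500.1; in the labels above (1S,3S,10R,11R,12R,13S,18S,20S) | CC[C@@H]1C2=C3N(CCCC2)[C@H]([C@@H]2C[C@H](C)C(=O)O2)C[C@]3(O)[C@H]2[C@@H]1OC(=O)[C@H]2C | target

**Count and risks**

Total steps: 16. Longest linear sequence: 15 (steps 1–6 and 8–16; step 7 is a one-step branch from 14).

Steps most likely to fail:

1. Step 10. The vinyl radical may be oxygenated or reduced before it closes the ring, or the C1 radical may take hydrogen from the stannane before it meets dioxygen, giving the deoxy ketone. Fallback, from 19 back to 21: the cyclisation would be run without oxygen in the presence of excess TEMPO (Bu3SnH, TEMPO, benzene, 70 °C), so that the persistent nitroxide intercepts the C1 radical and gives the C1 (2,2,6,6-tetramethylpiperidin-1-yl)oxy ether F1. Reductive N–O cleavage (Zn, AcOH/THF/H2O, rt) would then free the tertiary alcohol and rejoin the route at 21.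

2. Step 16. Ring closure at nitrogen to the seven-membered ring may be slow, leaving time for O→N acyl migration of the side-chain lactone onto the free amine or for C-alkylation at C9 through the enamine tautomer. Fallback, from 28 back to 31: the halide is exchanged before the nitrogen is unmasked (NaI, acetone, reflux), giving the primary iodide F2. Boc removal (TFA, CH2Cl2) and neutralisation (K2CO3, MeCN, rt) would then let imine formation be followed by iodide displacement at room temperature, where the side reactions are slower, ending at 31.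

3. Step 14. Facial selectivity at C18 may be poor if Felkin–Anh addition competes with the chelated pathway, and C3 of the aldehyde may epimerise. Fallback, from 23 back to 27: the aldehyde is bypassed by an iridium-catalysed transfer-hydrogenative 2-(alkoxycarbonyl)allylation of the primary alcohol 23 with the tert-butyl carbonate of ethyl 2-(hydroxymethyl)acrylate (chiral bisphosphine–iridium C,O-benzoate catalyst, Cs2CO3, THF, heat). In this reaction the catalyst, not the substrate, fixes C18 and the aldehyde exists only transiently on the metal; lactonisation gives 27. No compound outside the list arises on this detour (F0).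

Further compounds
F1 | step 10 | C1 (2,2,6,6-tetramethylpiperidin-1-yl)oxy ether of 21 | CC[C@@H]1[C@@H](CCCCCl)C(=O)[C@](ON4C(C)(C)CCCC4(C)C)(C[C@H](NC(=O)OC(C)(C)C)COCc3ccccc3)[C@H]2[C@@H]1OC(OC)C2=C
F2 | step 16 | 4-iodobutyl analogue of 28 | CC[C@@H]1[C@@H](CCCCI)C(=O)[C@](O)(C[C@H](NC(=O)OC(C)(C)C)[C@@H]3C[C@H](C)C(=O)O3)[C@H]2[C@@H]1OC(=O)[C@H]2C
F0 | step 14 | none | none
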